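Ring B is closed last by ring-closing metathesis (C8=C9) on a cyclopentane whose two chains on C1 and C5 are trans; before that come the anti-reduction of a C6 ketone and the bis-angeloylation (numbering: ring A = C1(CH3)–C2–C3–C4(OH, iPr)–C5(H); ring B = C5–C6(O)–C7–C8(CH3)=C9–C10(O)–C1).
Ring A is cut into the three-carbon unit C2–C1–C5, held as a cyclopropane, and the two-carbon unit C3–C4 (3-methylbut-1-yne); a samarium-ketyl radical relay ([3+2]) makes C2–C3 and C4–C5 in one operation.
Enabling feature: the acyl carbon C6 (on C5) and the oxygen on C10 (on C1) are 1,4-related across the ring-fusion bond C1–C5; one extra CH2 ties them into a six-membered 3-oxacyclohexanone, whose C6 ketone activates the exocyclic cyclopropane bond C5–C2.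
The temporary ring is removed again: Baeyer–Villiger oxidation turns the extra CH2 into a formaldehyde acetal carbon that is lost; the C4–OH comes from a convex-face epoxide, and C5 is inverted at the aldehyde stage.
Ring order: C10 stereocentre (catalytic vinylation) → cyclopropane with temporary oxacycle → ring A (key step) → ring B (metathesis); C6 is set last by hydroxyl-directed reduction.

Key step: step 5

Remark: β is the face of ring A that carries the C1 methyl group; both ester groups are read from the SMILES as angelates, (Z)-2-methylbut-2-enoates.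

Step 1
Reactants: 1 methacrolein
Product: 2 (R)-2-methylpenta-1,4-dien-3-ol
Conditions: Zn(CH=CH2)2 (salt-free, from ZnCl2 and vinylmagnesium bromide), (+)-DAIB (5 mol %), toluene, −20 → 0 °C; aq NH4Cl
Reagents that add atoms: divinylzinc, C=C[Zn]C=C
Why: Amino-alcohol-catalysed asymmetric 1,2-addition of an alkenylzinc to an aldehyde; the (+)-DAIB zinc complex should deliver the vinyl group to the Re face and set C10 as R.

Step 2
Reactants: 2 (R)-2-methylpenta-1,4-dien-3-ol
Product: 3 (R)-2-[(2-methylpenta-1,4-dien-3-yl)oxy]acetic acid
Conditions: NaH (2.5 equiv), BrCH2CO2H, THF, 0 → 40 °C; then dilute HCl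
Reagents that add atoms: bromoacetic acid, OC(=O)CBr
Why: Williamson etherification of the sodium alkoxide with sodium bromoacetate (SN2 at the primary bromide); the stereocentre is not touched.

Step 3
Reactants: 3 (R)-2-[(2-methylpenta-1,4-dien-3-yl)oxy]acetic acid
Product: 5 (R)-1-diazo-3-[(2-methylpenta-1,4-dien-3-yl)oxy]propan-2-one, via acid chloride 4 (not isolated)
Conditions: (COCl)2, DMF (cat.), CH2Cl2, 0 °C; evaporate; CH2N2 (3 equiv), Et2O, 0 °C
Reagents that add atoms: diazomethane, C=[N+]=[N-]
Why: Acid chloride formation, then acylation of diazomethane (Arndt–Eistert-type diazoketone synthesis); a second equivalent of diazomethane takes up the HCl.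

Step 4
Reactants: 5 (R)-1-diazo-3-[(2-methylpenta-1,4-dien-3-yl)oxy]propan-2-one
Product: 6 (1S,2R,6R)-2-ethenyl-1-methyl-3-oxabicyclo[4.1.0]heptan-5-one (vinyl anti to the cyclopropane CH2)
Conditions: Cu(acac)2 (5 mol %), benzene, 80 °C, slow addition of 5
Reagents that add atoms: none
Why: Copper-carbenoid intramolecular cyclopropanation of an α-diazoketone onto the more nucleophilic 1,1-disubstituted alkene; a chair-like six-membered transition state with the vinyl group pseudo-equatorial should relay C10 to C1 and C5, copper is chosen to suppress C–H insertion next to the ether oxygen, and a minor diastereomer would be removed by chromatography.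

Step 5
Reactants: 6 (1S,2R,6R)-2-ethenyl-1-methyl-3-oxabicyclo[4.1.0]heptan-5-one; 7 3-methylbut-1-yne
Product: 8 cis-fused bicyclic ketone (ring A cyclopentene with C3=C4 and 4-isopropyl, fused at C1–C5 to the 3-oxacyclohexanone C6(=O)–CH2–O–C10; 1-CH3 β, 5-H β, 10-vinyl β)
Conditions: SmI2 (20 mol %), Sm metal (20 mol %), 7 (10 equiv), THF, 55 °C, sealed tube
Reagents that add atoms: none
Why: SmI2 transfers one electron to the C6 ketone, the ketyl opens the exocyclic cyclopropane bond C5–C2, the primary radical at C2 adds to the terminal alkyne carbon (bond C2–C3), the vinyl radical at C4 attacks C5 of the trivalent-samarium enolate (bond C4–C5), and the new ketyl returns the electron, with samarium metal keeping the catalyst divalent. The closest known reaction type is the SmI2-catalysed radical-relay formal [3+2] cycloaddition of bicyclic alkyl cyclopropyl ketones (bicyclo[4.1.0]heptan-2-ones) with terminal alkynes. Ring A is closed by an intermolecular radical addition followed by a 5-exo-trig radical–enolate coupling. C1 is carried over from 6, and C5 is formed with 5-H cis to 1-CH3, because the tether from C1 can reach only the enolate face on which C2 stands; this cis fusion to the temporary ring is corrected in step 10 after that ring is opened. The step needs cleavage of the exocyclic and not the ring-fusion cyclopropane bond, which the six-membered ring should secure by holding C5–C2 parallel to the ketyl π system (the other mode would give a strained seven-membered enolate), and attack at the unsubstituted alkyne terminus, which is the normal radical regiochemistry. The C10 vinyl group should not interfere, because the C2 radical could reach it only by 4-exo or 5-endo closure.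

Step 6
Reactants: 8 cis-fused bicyclic ketone
Product: 10 3β,4β-epoxy 1,3-dioxepan-4-one (acyl acetal C6(=O)–O–CH2–O–C10 fused to ring A), via epoxy ketone 9 (not isolated)
Conditions: mCPBA (3 equiv), CH2Cl2, 0 → 23 °C
Reagents that add atoms: mCPBA, OOC(=O)c1cccc(Cl)c1
Why: Prilezhaev epoxidation of the trisubstituted cyclopentene from the convex β-face (the oxacycle covers the α-face) sets the C4–O bond β and leaves the monosubstituted vinyl group; Baeyer–Villiger oxidation then inserts oxygen between C6 and the oxygen-bearing CH2, the better migrating group.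

Step 7
Reactants: 10 3β,4β-epoxy 1,3-dioxepan-4-one
Product: 11 ring A Weinreb amide (1β-CH3, 1α-[(R)-1-hydroxyallyl], 3β,4β-epoxy, 4α-isopropyl, 5α-C(=O)N(OMe)Me)
Conditions: MeNH(OMe)·HCl, iPrMgCl, THF, −20 → 0 °C
Reagents that add atoms: N,O-dimethylhydroxylamine hydrochloride, CNOC.Cl
Why: Aminolysis of the activated acyl acetal by the chloromagnesium amide (Weinreb amide formation); the released hemiacetal alkoxide loses formaldehyde and frees the C10 hydroxyl, and the hindered epoxide should survive at low temperature.

Step 8
Reactants: 11 ring A Weinreb amide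
Product: 12 10-O-tert-butyldimethylsilyl ether of 11
Conditions: TBSCl, imidazole, DMF, 40 °C
Reagents that add atoms: tert-butyldimethylsilyl chloride, CC(C)(C)[Si](C)(C)Cl
Why: Silylation of the secondary allylic alcohol under imidazole conditions; a silyl triflate is avoided because it could isomerise the epoxide.

Step 9
Reactants: 12 10-O-silyl Weinreb amide
Product: 13 diol (5α-CH2OH, 4β-OH, 4α-isopropyl, 1β-CH3, 1α-[(R)-1-(silyloxy)allyl]cyclopentane)
Conditions: LiEt3BH (5 equiv), THF, 0 → 23 °C
Reagents that add atoms: none
Why: The trialkylborohydride reduces the Weinreb amide to the primary alcohol and opens the trisubstituted epoxide by SN2 attack at the less substituted C3 from the α-face, which leaves the tertiary C4–OH β.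

Step 10
Reactants: 13 diol
Product: 15 trans-aldehyde (5β-CHO, 5-H α), via cis-aldehyde 14 (not isolated)
Conditions: Dess–Martin periodinane, CH2Cl2, 0 °C; then DBU (0.3 equiv), 23 → 40 °C
Reagents that add atoms: none
Why: Dess–Martin oxidation of the primary alcohol, then amidine-catalysed epimerisation α to the aldehyde under thermodynamic control: the formyl group leaves the α-face (cis to both the isopropyl group and the C10 side chain) for the β-face (cis to 4-OH and 1-CH3), which sets C5 and the trans relation of the two chains needed for ring B.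

Step 11
Reactants: 15 trans-aldehyde
Product: 16 methallyl carbinol (mixture of C6 epimers)
Conditions: CH2=C(CH3)CH2MgCl (2.5 equiv), THF, −78 °C; aq NH4Cl
Reagents that add atoms: 2-methylallylmagnesium chloride, C=C(C)C[Mg]Cl
Why: Grignard 1,2-addition to the aldehyde (one equivalent is consumed by the tertiary hydroxyl); the C6 configuration does not matter because C6 is oxidised in the next step.

Step 12
Reactants: 16 methallyl carbinol
Product: 17 methallyl ketone (C6 ketone on C5β)
Conditions: Dess–Martin periodinane, CH2Cl2, 0 → 23 °C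
Reagents that add atoms: none
Why: Dess–Martin oxidation under neutral conditions should give the β,γ-unsaturated ketone without moving the alkene into conjugation.

Step 13
Reactants: 17 methallyl ketone
Product: 18 4β-hydroxy-10α-(tert-butyldimethylsilyloxy)dauc-8-en-6-one (trans-fused)
Conditions: second-generation Grubbs catalyst, RuCl2(=CHPh)(H2IMes)(PCy3) (5 mol %), CH2Cl2 (2 mM), 40 °C
Reagents that add atoms: none
Why: Ring-closing metathesis of the 1,1-disubstituted and the monosubstituted alkene closes ring B as the trisubstituted C8=C9 cycloheptene; the trans chains give the trans-fused bicycle and no stereocentre is touched.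

Step 14
Reactants: 18 β-hydroxy ketone
Product: 19 10α-(tert-butyldimethylsilyloxy)dauc-8-ene-4β,6α-diol
Conditions: Me4NBH(OAc)3, AcOH/MeCN (1:1), −30 °C
Reagents that add atoms: none
Why: Evans–Saksena hydroxyl-directed reduction: the alkoxy(diacetoxy)borohydride on O4 delivers hydride intramolecularly to the ketone face on which O4 lies, which should give the anti-1,3-diol (C6–OH α).

Step 15
Reactants: 19 silyl ether diol
Product: 20 dauc-8-ene-4β,6α,10α-triol
Conditions: HF·pyridine, pyridine, THF, 0 → 23 °C
Reagents that add atoms: none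
Why: Fluoride cleavage of the secondary silyl ether; buffered HF·pyridine should tolerate the tertiary and the allylic alcohol.

Step 16
Reactants: 20 triol; 21 angelic acid
Product: 23 target, (1S,4R,5S,6S,10R)-4-hydroxydauc-8-ene-6,10-diyl bis[(Z)-2-methylbut-2-enoate], via 6-mono-angelate 22 (not isolated)
Conditions: 21 (3 equiv), 2,4,6-trichlorobenzoyl chloride, Et3N, toluene, 23 °C; then 20, DMAP, toluene, 80 °C
Reagents that add atoms: none
Why: Yamaguchi esterification through the mixed 2,4,6-trichlorobenzoic angelic anhydride acylates both secondary alcohols, leaves the hindered tertiary C4–OH free and is the usual way to keep the Z geometry of the angeloyl group.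

Compound list
1 | methacrolein | C=C(C)C=O | starting material
2 | (R)-2-methylpenta-1,4-dien-3-ol | C=C(C)[C@H](O)C=C | intermediate
3 | (R)-2-[(2-methylpenta-1,4-dien-3-yl)oxy]acetic acid | C=C(C)[C@H](OCC(=O)O)C=C | intermediate
4 | (R)-2-[(2-methylpenta-1,4-dien-3-yl)oxy]acetyl chloride (not isolated) | C=C(C)[C@H](OCC(=O)Cl)C=C | intermediate
5 | (R)-1-diazo-3-[(2-methylpenta-1,4-dien-3-yl)oxy]propan-2-one | C=C(C)[C@H](OCC(=O)C=[N+]=[N-])C=C | intermediate
6 | (1S,2R,6R)-2-ethenyl-1-methyl-3-oxabicyclo[4.1.0]heptan-5-one | O=C1CO[C@H](C=C)[C@@]2(C)C[C@@H]12 | intermediate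
7 | 3-methylbut-1-yne | CC(C)C#C | starting material
8 | cis-fused bicyclic ketone, ring A cyclopentene on the 3-oxacyclohexanone | O=C1CO[C@H](C=C)[C@@]2(C)CC=C(C(C)C)[C@@H]12 | intermediate
9 | 3β,4β-epoxide of 8 (not isolated) | O=C1CO[C@H](C=C)[C@@]2(C)C[C@@H]3O[C@]3(C(C)C)[C@@H]12 | intermediate
10 | 3β,4β-epoxy 1,3-dioxepan-4-one (acyl acetal) | O=C1OCO[C@H](C=C)[C@@]2(C)C[C@@H]3O[C@]3(C(C)C)[C@@H]12 | intermediate
11 | ring A Weinreb amide with epoxide and free 10-OH | CON(C)C(=O)[C@@H]1[C@@]2(C(C)C)O[C@H]2C[C@]1(C)[C@H](O)C=C | intermediate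
12 | 10-O-tert-butyldimethylsilyl ether of 11 | CON(C)C(=O)[C@@H]1[C@@]2(C(C)C)O[C@H]2C[C@]1(C)[C@H](O[Si](C)(C)C(C)(C)C)C=C | intermediate
13 | diol, 5α-CH2OH and 4β-OH | OC[C@@H]1[C@](O)(C(C)C)CC[C@]1(C)[C@H](O[Si](C)(C)C(C)(C)C)C=C | intermediate
14 | cis-aldehyde, 5α-CHO (not isolated) | O=C[C@@H]1[C@](O)(C(C)C)CC[C@]1(C)[C@H](O[Si](C)(C)C(C)(C)C)C=C | intermediate
15 | trans-aldehyde, 5β-CHO | O=C[C@H]1[C@](O)(C(C)C)CC[C@]1(C)[C@H](O[Si](C)(C)C(C)(C)C)C=C | intermediate
16 | methallyl carbinol, C6 epimers | C=C(C)CC(O)[C@H]1[C@](O)(C(C)C)CC[C@]1(C)[C@H](O[Si](C)(C)C(C)(C)C)C=C | intermediate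
17 | methallyl ketone | C=C(C)CC(=O)[C@H]1[C@](O)(C(C)C)CC[C@]1(C)[C@H](O[Si](C)(C)C(C)(C)C)C=C | intermediate
18 | 4β-hydroxy-10α-(tert-butyldimethylsilyloxy)dauc-8-en-6-one | O=C1CC(C)=C[C@@H](O[Si](C)(C)C(C)(C)C)[C@@]2(C)CC[C@@](O)(C(C)C)[C@H]12 | intermediate
19 | 10α-(tert-butyldimethylsilyloxy)dauc-8-ene-4β,6α-diol | O[C@H]1CC(C)=C[C@@H](O[Si](C)(C)C(C)(C)C)[C@@]2(C)CC[C@@](O)(C(C)C)[C@H]12 | intermediate
20 | dauc-8-ene-4β,6α,10α-triol | O[C@H]1CC(C)=C[C@@H](O)[C@@]2(C)CC[C@@](O)(C(C)C)[C@H]12 | intermediate
21 | angelic acid, (Z)-2-methylbut-2-enoic acid | C/C=C(/C)C(=O)O | starting material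
22 | 6-O-angeloyl triol (not isolated) | C/C=C(/C)C(=O)O[C@H]1CC(C)=C[C@@H](O)[C@@]2(C)CC[C@@](O)(C(C)C)[C@H]12 | intermediate
23 | target, 6α,10α-bis(angeloyloxy)dauc-8-en-4β-ol | C/C=C(/C)C(=O)O[C@H]1CC(C)=C[C@@H](OC(=O)/C(C)=C\C)[C@@]2(C)CC[C@@](O)(C(C)C)[C@H]12 | target

Total step count: 16. Longest linear sequence: 16 steps, from methacrolein.

Steps most likely to fail

Step 5, the key step. The radical relay may be diverted by fragmentation of the ring-fusion bond C5–C1, by reductive loss of the α-alkoxy group, or by hydrogen abstraction from THF before the primary radical finds the unactivated alkyne. The fallback makes the same two bonds in a two-electron manifold: Ni(cod)2 (zerovalent nickel) with Me2AlCl catalyses the [3+2] cycloaddition of cyclopropyl ketones with alkynes by oxidative addition into the less hindered C5–C2 bond (six-membered oxa-nickelacycle), alkyne insertion with the unsubstituted carbon next to C2, and C–C reductive elimination at C5. It sets out from 6 and 7 and comes back at 8; it makes no new compound.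

Step 6. The Baeyer–Villiger step may let the ring-fusion carbon C5 migrate instead of the oxygen-bearing CH2, and the acid by-product may open the trisubstituted epoxide. The fallback changes the temporary ring to one whose excision is unambiguous. It sets out from 2: oxalyl chloride gives the chlorooxoacetate F1, diazomethane the diazopyruvate ester F2, and intramolecular cyclopropanation (Rh2(OAc)4) the α-keto lactone F3, (1S,2R,6R)-2-ethenyl-1-methyl-3-oxabicyclo[4.1.0]heptane-4,5-dione. The radical relay with 7 as in step 5 gives the cis-fused keto lactone F4. mCPBA then epoxidises the cyclopentene and cleaves the 1,2-dicarbonyl unit; the extra carbonyl carbon leaves as CO2 and the hydroxy acid closes to the epoxy γ-lactone F5. Aminolysis of F5 under the conditions of step 7 comes back at 11.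

Step 10. Retro-aldol fragmentation of the β-hydroxy aldehyde or β-elimination of the tertiary hydroxyl may compete with the slow inversion at the hindered C5. The fallback moves the equilibration to the ester oxidation level, where both side reactions are much slower. It sets out from 13: Dess–Martin oxidation and then Pinnick oxidation (NaClO2, NaH2PO4, 2-methylbut-2-ene) give the cis-acid F6, and trimethylsilyldiazomethane the cis methyl ester F7. NaOMe in MeOH equilibrates it to the trans methyl ester F8, and DIBAL-H at −78 °C comes back at 15.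

Further compounds
F0 | step 5 | none | none
F1 | step 6 | (R)-2-methylpenta-1,4-dien-3-yl 2-chloro-2-oxoacetate | C=C(C)[C@H](OC(=O)C(=O)Cl)C=C
F2 | step 6 | (R)-2-methylpenta-1,4-dien-3-yl 3-diazo-2-oxopropanoate | C=C(C)[C@H](OC(=O)C(=O)C=[N+]=[N-])C=C
F3 | step 6 | (1S,2R,6R)-2-ethenyl-1-methyl-3-oxabicyclo[4.1.0]heptane-4,5-dione | O=C1C(=O)O[C@H](C=C)[C@@]2(C)C[C@@H]12
F4 | step 6 | cis-fused α-keto lactone with ring A cyclopentene | O=C1C(=O)O[C@H](C=C)[C@@]2(C)CC=C(C(C)C)[C@@H]12
F5 | step 6 | 3β,4β-epoxy γ-lactone (C6(=O)–O–C10) fused to ring A | O=C1O[C@H](C=C)[C@@]2(C)C[C@@H]3O[C@]3(C(C)C)[C@@H]12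
F6 | step 10 | cis-acid, 5α-CO2H | OC(=O)[C@@H]1[C@](O)(C(C)C)CC[C@]1(C)[C@H](O[Si](C)(C)C(C)(C)C)C=C
F7 | step 10 | cis methyl ester, 5α-CO2CH3 | COC(=O)[C@@H]1[C@](O)(C(C)C)CC[C@]1(C)[C@H](O[Si](C)(C)C(C)(C)C)C=C
F8 | step 10 | trans methyl ester, 5β-CO2CH3 | COC(=O)[C@H]1[C@](O)(C(C)C)CC[C@]1(C)[C@H](O[Si](C)(C)C(C)(C)C)C=C
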